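## Retrosynthetic overview

1. The target is two 4-hydroxy-1-tetralones (rings A/B with C1–C8a; rings C/D with C1′–C8a′) joined C3–C7′. In each, carbinol C4 and ketone C1 sit on neighbouring arene carbons (C4a, C8a), so each ketone ring is the ring-expanded isomer of a γ-aryl-γ-butyrolactone: the C4 oxygen can hold the C1 acyl group, and a carbanion at C8a can take it over.
2. Key disconnection: C1–C8a (ring B) and, in the same operation, C1′–C8a′ (ring D), by double Br/Li exchange and intramolecular acyl transfer in bis-lactone dibromide 19, which already carries C3, C4 and C4′.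
3. 19 comes from bis-homoallylic diol 16 by two-directional hydroboration/oxidation and aerobic oxidative lactonization.
4. 16 comes from aldehyde 4 and (E)-γ-aryl allylboronate 15 (anti-selective, acid-catalyst-controlled allylboration sets C3 and C4); C4′ comes from an earlier catalyst-controlled allylboration of aldehyde 9.
5. Both arenes derive from 3-bromo-5-methylphenol; ring order: the two lactone rings (step 13), then rings B and D together (step 14).

Key step: step 14

Assumption: the two chiral phosphoric acids are taken to show their usual facial sense with these ortho-substituted aldehydes; if the sense proves opposite, the antipodal acid is used.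

## Route

Step 1
Reactants: 1 3-bromo-5-methylphenol
Product: 2 1-bromo-3-(methoxymethoxy)-5-methylbenzene
Conditions: NaH, MOMCl, THF/DMF, 0 °C to rt
Reagents that add atoms: chloromethyl methyl ether (MOMCl), COCCl
Why: Williamson-type O-alkylation of the sodium phenoxide installs the MOM acetal, which directs the later ortho-metalations, withstands the organolithium steps and leaves under mild acid.

Step 2
Reactants: 2 1-bromo-3-(methoxymethoxy)-5-methylbenzene
Product: 4 2-bromo-6-(methoxymethoxy)-4-methylbenzaldehyde, via aryllithium 3 (not isolated)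
Conditions: LiN(i-Pr)2, THF, −78 °C; DMF, −78 to 0 °C; 1 M HCl, 0 °C
Reagents that add atoms: N,N-dimethylformamide, CN(C)C=O
Why: directed ortho-metalation removes the ring proton flanked by Br and OMOM (the most acidic one; −78 °C keeps the ortho-bromo aryllithium from losing LiBr), and formylation with DMF gives the aldehyde that will become C4 with the bromine on the future C8a.

Step 3
Reactants: 2 1-bromo-3-(methoxymethoxy)-5-methylbenzene
Product: 6 3-(methoxymethoxy)-5-methylbenzaldehyde, via aryllithium 5 (not isolated)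
Conditions: n-BuLi, THF, −78 °C; DMF; 1 M HCl, 0 °C
Reagents that add atoms: N,N-dimethylformamide, CN(C)C=O
Why: bromine–lithium exchange is much faster than ring deprotonation at −78 °C, and the aryllithium is formylated by DMF at the carbon that will become C4a′.

Step 4
Reactants: 6 3-(methoxymethoxy)-5-methylbenzaldehyde
Product: 9 2-bromo-3-(methoxymethoxy)-5-methylbenzaldehyde, via lithium amino alkoxide 7 (not isolated), via ortho-lithiated amino alkoxide 8 (not isolated)
Conditions: LiN(Me)CH2CH2NMe2 (from Me2NCH2CH2NHMe and n-BuLi), THF, −20 °C; n-BuLi, −20 °C; BrCCl2CCl2Br, −78 °C; 1 M HCl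
Reagents that add atoms: 1,2-dibromo-1,1,2,2-tetrachloroethane, BrC(Cl)(Cl)C(Cl)(Cl)Br
Why: in situ protection of the aldehyde as an α-amino alkoxide and directed ortho-lithiation at the position between this group and OMOM (both direct there), then electrophilic bromination and hydrolysis, place the bromine on the future C8a′.

Step 5
Reactants: 9 2-bromo-3-(methoxymethoxy)-5-methylbenzaldehyde
Product: 10 (1R)-1-[2-bromo-3-(methoxymethoxy)-5-methylphenyl]but-3-en-1-ol
Conditions: allylB(pin), (R)-TRIP (5 mol %), toluene, −30 °C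
Reagents that add atoms: allylboronic acid pinacol ester, C=CCB1OC(C)(C)C(C)(C)O1
Why: chiral-phosphoric-acid-catalysed allylboration through a closed chair transition state, in which the (R)-acid is expected to expose the Re face of the aldehyde, sets C4′ as R.

Step 6
Reactants: 10 (1R)-1-[2-bromo-3-(methoxymethoxy)-5-methylphenyl]but-3-en-1-ol
Product: 11 (1R)-1-(2-bromo-3-hydroxy-5-methylphenyl)but-3-en-1-ol
Conditions: HCl (1.25 M in MeOH), 35 °C
Reagents that add atoms: none
Why: acid-catalysed transacetalization to methanol frees the phenol needed for step 7, while the benzylic carbinol, which has no ortho or para donor, should not ionize.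

Step 7
Reactants: 11 (1R)-1-(2-bromo-3-hydroxy-5-methylphenyl)but-3-en-1-ol
Product: 12 3-bromo-2-hydroxy-4-[(1R)-1-hydroxybut-3-en-1-yl]-6-methylbenzaldehyde
Conditions: MgCl2, Et3N, (CH2O)n, MeCN, reflux
Reagents that add atoms: formaldehyde (as paraformaldehyde), C=O
Why: magnesium-mediated ortho-formylation (Casnati–Skattebøl) delivers formaldehyde within the magnesium phenoxide chelate, so only the single free ortho position (future C7′, between OH and CH3) is formylated and the para position is left alone.

Step 8
Reactants: 12 3-bromo-2-hydroxy-4-[(1R)-1-hydroxybut-3-en-1-yl]-6-methylbenzaldehyde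
Product: 13 3-bromo-4-[(1R)-1-hydroxybut-3-en-1-yl]-2-(methoxymethoxy)-6-methylbenzaldehyde
Conditions: MOMCl, K2CO3, acetone, rt
Reagents that add atoms: chloromethyl methyl ether (MOMCl), COCCl
Why: Williamson-type alkylation under carbonate conditions is selective for the phenoxide over the secondary alcohol.

Step 9
Reactants: 13 3-bromo-4-[(1R)-1-hydroxybut-3-en-1-yl]-2-(methoxymethoxy)-6-methylbenzaldehyde
Product: 14 (1R)-1-[2-bromo-4-(1-hydroxyprop-2-en-1-yl)-3-(methoxymethoxy)-5-methylphenyl]but-3-en-1-ol
Conditions: CH2=CHMgBr (2.5 equiv), THF, −78 to 0 °C; aq. NH4Cl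
Reagents that add atoms: vinylmagnesium bromide, C=C[Mg]Br
Why: Grignard 1,2-addition to the aldehyde (one equivalent is spent on the free hydroxyl) gives the aryl vinyl carbinol as a mixture of epimers, which does not matter because this centre is erased in step 10.

Step 10
Reactants: 14 (1R)-1-[2-bromo-4-(1-hydroxyprop-2-en-1-yl)-3-(methoxymethoxy)-5-methylphenyl]but-3-en-1-ol
Product: 15 (1R)-1-{2-bromo-3-(methoxymethoxy)-5-methyl-4-[(1E)-3-(4,4,5,5-tetramethyl-1,3,2-dioxaborolan-2-yl)prop-1-en-1-yl]phenyl}but-3-en-1-ol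
Conditions: B2pin2, Pd(MeCN)4(BF4)2 (5 mol %), DMSO/MeOH, rt to 40 °C
Reagents that add atoms: bis(pinacolato)diboron, CC1(C)OB(OC1(C)C)B1OC(C)(C)C(C)(C)O1
Why: palladium-catalysed deoxygenative borylation of the allylic alcohol via an η3-allyl complex puts boron on the unsubstituted terminus and gives the conjugated (E)-γ-aryl allylboronate, while the homoallylic carbinol cannot form an allyl complex and stays.

Step 11
Reactants: 15 (1R)-1-{2-bromo-3-(methoxymethoxy)-5-methyl-4-[(1E)-3-(4,4,5,5-tetramethyl-1,3,2-dioxaborolan-2-yl)prop-1-en-1-yl]phenyl}but-3-en-1-ol; 4 2-bromo-6-(methoxymethoxy)-4-methylbenzaldehyde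
Product: 16 (1S,2R)-1-[2-bromo-6-(methoxymethoxy)-4-methylphenyl]-2-{3-bromo-4-[(1R)-1-hydroxybut-3-en-1-yl]-2-(methoxymethoxy)-6-methylphenyl}but-3-en-1-ol
Conditions: (S)-TRIP (10 mol %), 4 Å molecular sieves, toluene, 0 °C to rt
Reagents that add atoms: none
Why: chiral-phosphoric-acid-catalysed allylboration through a closed chair (Zimmerman–Traxler) transition state, in which the (E)-geometry of 15 fixes the anti C3/C4 relationship and the (S)-acid is expected to expose the Si face of 4, sets C4 as S and C3 as R, the remote C4′ centre playing no part.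

Step 12
Reactants: 16 (1S,2R)-1-[2-bromo-6-(methoxymethoxy)-4-methylphenyl]-2-{3-bromo-4-[(1R)-1-hydroxybut-3-en-1-yl]-2-(methoxymethoxy)-6-methylphenyl}but-3-en-1-ol
Product: 18 (1S,2R)-1-[2-bromo-6-(methoxymethoxy)-4-methylphenyl]-2-{3-bromo-4-[(1R)-1,4-dihydroxybutyl]-2-(methoxymethoxy)-6-methylphenyl}butane-1,4-diol, via tetrakis-borane adduct 17 (not isolated)
Conditions: 9-BBN (6 equiv), THF, 0 °C to rt; NaOH, H2O2, 0 °C to rt
Reagents that add atoms: hydrogen peroxide, OO
Why: anti-Markovnikov hydroboration of both terminal alkenes with the bulky borane (the two hydroxyls are tied up as borinates, hence the excess) and oxidation with retention give both primary alcohols without touching a stereocentre.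

Step 13
Reactants: 18 (1S,2R)-1-[2-bromo-6-(methoxymethoxy)-4-methylphenyl]-2-{3-bromo-4-[(1R)-1,4-dihydroxybutyl]-2-(methoxymethoxy)-6-methylphenyl}butane-1,4-diol
Product: 19 (4R,5S)-5-[2-bromo-6-(methoxymethoxy)-4-methylphenyl]-4-{3-bromo-2-(methoxymethoxy)-6-methyl-4-[(2R)-5-oxooxolan-2-yl]phenyl}oxolan-2-one
Conditions: Cu(MeCN)4OTf, 4,4′-dimethoxy-2,2′-bipyridine, TEMPO, N-methylimidazole (all catalytic), MeCN, air, rt
Reagents that add atoms: none
Why: copper/nitroxyl aerobic oxidative lactonization oxidizes only the primary alcohols; each aldehyde is trapped by its γ-hydroxyl as a lactol and oxidized on to the lactone, the hindered secondary benzylic carbinols being spared, so the anti diol becomes the trans-4,5-disubstituted lactone.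

Step 14
Reactants: 19 (4R,5S)-5-[2-bromo-6-(methoxymethoxy)-4-methylphenyl]-4-{3-bromo-2-(methoxymethoxy)-6-methyl-4-[(2R)-5-oxooxolan-2-yl]phenyl}oxolan-2-one
Product: 22 (3R,4S)-4-hydroxy-3-[(5R)-5-hydroxy-1-(methoxymethoxy)-3-methyl-8-oxo-5,6,7,8-tetrahydronaphthalen-2-yl]-5-(methoxymethoxy)-7-methyl-3,4-dihydronaphthalen-1(2H)-one, via dilithio bis-lactone 20 (not isolated), via bridged bis-hemiketal dialkoxide 21 (not isolated)
Conditions: t-BuLi (4.2 equiv), THF/Et2O/pentane, −100 to −78 °C; AcOH, −78 °C to rt
Reagents that add atoms: none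
Why: Two fast bromine–lithium exchanges (two t-BuLi per bromide, −100 °C) place carbanions on C8a and C8a′, each ortho to the arene carbon that carries a γ-lactone, and each aryllithium adds to the carbonyl carbon of its own lactone (C1, C1′) to give a benzo-fused 7-oxabicyclo[2.2.1]heptane hemiketal alkoxide (21) that opens by cleavage of the acyl C–O bond to the γ-alkoxy aryl ketone, a net 1,4 O→C acyl shift that turns each γ-aryl-γ-butyrolactone into a 4-hydroxy-1-tetralone. The closest known reaction types are the Parham cycloacylation (halogen–lithium exchange followed by intramolecular acylation by an ester or amide) and the anionic homo-Fries rearrangement of ortho-lithiated benzylic esters. Rings B and D are each closed by 6-exo-trig attack of the aryl carbon on the lactone C=O (bonds C1–C8a and C1′–C8a′), the approach perpendicular to the ester plane lying in the plane of the arene. No stereocentre is created or touched: C3, C4 and C4′ keep the configuration set in steps 5 and 11 because only acyl C–O bonds break and none of these centres is α to a carbonyl, so the trans-lactone becomes the cis 3-aryl-4-hydroxy arrangement and the (R)-lactone the (R)-carbinol C4′. The step needs the exchange to outrun addition of t-BuLi to the lactones and α-deprotonation (secured by the rate of Br/Li exchange at −100 °C) and each aryllithium to choose its own lactone (only that closure passes through a six-membered ring, the other carbonyl demanding a meta-bridged or macrocyclic transition state). Over-addition is held back because the ketones stay masked as hemiketal alkoxides or appear only after the aryllithium has been used up intramolecularly, and the acid quench at −78 °C then frees 22.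

Step 15
Reactants: 22 (3R,4S)-4-hydroxy-3-[(5R)-5-hydroxy-1-(methoxymethoxy)-3-methyl-8-oxo-5,6,7,8-tetrahydronaphthalen-2-yl]-5-(methoxymethoxy)-7-methyl-3,4-dihydronaphthalen-1(2H)-one
Product: 23 (3R,4S)-4,5-dihydroxy-3-[(5R)-1,5-dihydroxy-3-methyl-8-oxo-5,6,7,8-tetrahydronaphthalen-2-yl]-7-methyl-3,4-dihydronaphthalen-1(2H)-one (CNP0228272.3)
Conditions: HCl (1.25 M in MeOH), 35 °C
Reagents that add atoms: none
Why: acid-catalysed transacetalization removes both aryl MOM groups, methanol as solvent trapping the methoxymethyl cation as dimethoxymethane so that no cyclic formal forms across O5/O4, and both benzylic carbinols are protected against ionization by their ortho acyl groups.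

## Compound list

1 | 3-bromo-5-methylphenol | Cc1cc(O)cc(Br)c1 | starting material
2 | 1-bromo-3-(methoxymethoxy)-5-methylbenzene | COCOc1cc(C)cc(Br)c1 | intermediate
3 | [2-bromo-6-(methoxymethoxy)-4-methylphenyl]lithium | [Li]c1c(Br)cc(C)cc1OCOC | intermediate (not isolated)
4 | 2-bromo-6-(methoxymethoxy)-4-methylbenzaldehyde | O=Cc1c(Br)cc(C)cc1OCOC | intermediate
5 | [3-(methoxymethoxy)-5-methylphenyl]lithium | [Li]c1cc(C)cc(OCOC)c1 | intermediate (not isolated)
6 | 3-(methoxymethoxy)-5-methylbenzaldehyde | O=Cc1cc(C)cc(OCOC)c1 | intermediate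
7 | lithium {[2-(dimethylamino)ethyl](methyl)amino}[3-(methoxymethoxy)-5-methylphenyl]methanolate | CN(C)CCN(C)C(O[Li])c1cc(C)cc(OCOC)c1 | intermediate (not isolated)
8 | 2-lithio derivative of 7 (lithium between the amino alkoxide carbon and OMOM) | CN(C)CCN(C)C(O[Li])c1cc(C)cc(OCOC)c1[Li] | intermediate (not isolated)
9 | 2-bromo-3-(methoxymethoxy)-5-methylbenzaldehyde | O=Cc1cc(C)cc(OCOC)c1Br | intermediate
10 | (1R)-1-[2-bromo-3-(methoxymethoxy)-5-methylphenyl]but-3-en-1-ol | C=CC[C@@H](O)c1cc(C)cc(OCOC)c1Br | intermediate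
11 | (1R)-1-(2-bromo-3-hydroxy-5-methylphenyl)but-3-en-1-ol | C=CC[C@@H](O)c1cc(C)cc(O)c1Br | intermediate
12 | 3-bromo-2-hydroxy-4-[(1R)-1-hydroxybut-3-en-1-yl]-6-methylbenzaldehyde | C=CC[C@@H](O)c1cc(C)c(C=O)c(O)c1Br | intermediate
13 | 3-bromo-4-[(1R)-1-hydroxybut-3-en-1-yl]-2-(methoxymethoxy)-6-methylbenzaldehyde | C=CC[C@@H](O)c1cc(C)c(C=O)c(OCOC)c1Br | intermediate
14 | (1R)-1-[2-bromo-4-(1-hydroxyprop-2-en-1-yl)-3-(methoxymethoxy)-5-methylphenyl]but-3-en-1-ol (epimers at the allylic carbinol) | C=CC[C@@H](O)c1cc(C)c(C(O)C=C)c(OCOC)c1Br | intermediate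
15 | (1R)-1-{2-bromo-3-(methoxymethoxy)-5-methyl-4-[(1E)-3-(4,4,5,5-tetramethyl-1,3,2-dioxaborolan-2-yl)prop-1-en-1-yl]phenyl}but-3-en-1-ol | C=CC[C@@H](O)c1cc(C)c(/C=C/CB2OC(C)(C)C(C)(C)O2)c(OCOC)c1Br | intermediate
16 | (1S,2R)-1-[2-bromo-6-(methoxymethoxy)-4-methylphenyl]-2-{3-bromo-4-[(1R)-1-hydroxybut-3-en-1-yl]-2-(methoxymethoxy)-6-methylphenyl}but-3-en-1-ol | O[C@H](c1c(Br)cc(C)cc1OCOC)[C@H](C=C)c1c(C)cc([C@H](O)CC=C)c(Br)c1OCOC | intermediate
17 | adduct of 16 with four 9-borabicyclo[3.3.1]nonane units (C–B at both chain termini, O–B at both carbinols) | O(B3C2CCCC3CCC2)[C@H](c1c(Br)cc(C)cc1OCOC)[C@H](CCB4C5CCCC4CCC5)c1c(C)cc([C@H](OB6C7CCCC6CCC7)CCCB8C9CCCC8CCC9)c(Br)c1OCOC | intermediate (not isolated)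
18 | (1S,2R)-1-[2-bromo-6-(methoxymethoxy)-4-methylphenyl]-2-{3-bromo-4-[(1R)-1,4-dihydroxybutyl]-2-(methoxymethoxy)-6-methylphenyl}butane-1,4-diol | O[C@H](c1c(Br)cc(C)cc1OCOC)[C@H](CCO)c1c(C)cc([C@H](O)CCCO)c(Br)c1OCOC | intermediate
19 | (4R,5S)-5-[2-bromo-6-(methoxymethoxy)-4-methylphenyl]-4-{3-bromo-2-(methoxymethoxy)-6-methyl-4-[(2R)-5-oxooxolan-2-yl]phenyl}oxolan-2-one | O=C1C[C@H](c2c(C)cc([C@H]3CCC(=O)O3)c(Br)c2OCOC)[C@@H](c2c(Br)cc(C)cc2OCOC)O1 | intermediate
20 | dilithio derivative of 19 (lithium in place of both bromines) | O=C1C[C@H](c2c(C)cc([C@H]3CCC(=O)O3)c([Li])c2OCOC)[C@@H](c2c([Li])cc(C)cc2OCOC)O1 | intermediate (not isolated)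
21 | bis(lithium hemiketal alkoxide) with a 1,4-epoxy bridge across each new ring (C1–O–C4 and C1′–O–C4′) | [Li]O[C@]12C[C@H](c3c(C)cc4c(c3OCOC)[C@]5(O[Li])CC[C@H]4O5)[C@H](O1)c1c(OCOC)cc(C)cc12 | intermediate (not isolated)
22 | (3R,4S)-4-hydroxy-3-[(5R)-5-hydroxy-1-(methoxymethoxy)-3-methyl-8-oxo-5,6,7,8-tetrahydronaphthalen-2-yl]-5-(methoxymethoxy)-7-methyl-3,4-dihydronaphthalen-1(2H)-one | Cc1cc(OCOC)c2c(c1)C(=O)C[C@H](c1c(C)cc3c(c1OCOC)C(=O)CC[C@H]3O)[C@@H]2O | intermediate
23 | (3R,4S)-4,5-dihydroxy-3-[(5R)-1,5-dihydroxy-3-methyl-8-oxo-5,6,7,8-tetrahydronaphthalen-2-yl]-7-methyl-3,4-dihydronaphthalen-1(2H)-one | Cc1cc(O)c2c(c1)C(=O)C[C@H](c1c(C)cc3c(c1O)C(=O)CC[C@H]3O)[C@@H]2O | target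

## Step count and risks

Total step count: 15. Longest linear sequence: 14 steps (steps 1, 3–15); step 2 is the side branch to aldehyde 4.

Steps most likely to fail:

1. Step 14. The exchange at the more hindered ring-C bromide may lag behind, so that a ketone already released in one half meets organolithium still present; proton transfer from a lactone α-CH2 to an aryllithium may also compete. The fallback sets out from 19. Both lactones are opened with Me(MeO)NH·HCl/i-PrMgCl (THF, −20 °C) to (3R,4S)-4-[2-bromo-6-(methoxymethoxy)-4-methylphenyl]-3-{3-bromo-4-[(1R)-1-hydroxy-4-[methoxy(methyl)amino]-4-oxobutyl]-2-(methoxymethoxy)-6-methylphenyl}-4-hydroxy-N-methoxy-N-methylbutanamide F1. This is used at once: the two carbinols are masked as magnesium alkoxides (i-PrMgCl, −78 °C), and t-BuLi (4 equiv, −78 °C) triggers a double Parham cycloacylation onto the Weinreb amides, whose N,O-chelated tetrahedral adducts cannot release a ketone before aqueous work-up. The fallback rejoins the route at 22.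

2. Step 11. C–C bond formation between two doubly ortho-substituted partners may be slow, with protodeboronation of 15 competing, or the acid may fail to control the aldehyde face. The fallback sets out from 4 and 15 and gives up catalyst control. The partners are joined thermally (toluene, 60 °C, no acid) through the same closed chair transition state, which keeps the anti relationship but should give both anti adducts: 16 and (1R,2S)-1-[2-bromo-6-(methoxymethoxy)-4-methylphenyl]-2-{3-bromo-4-[(1R)-1-hydroxybut-3-en-1-yl]-2-(methoxymethoxy)-6-methylphenyl}but-3-en-1-ol F2. Because 15 is a single enantiomer, these are diastereomers; they are separated by chromatography, F2 is set aside, and the route is rejoined at 16.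

3. Step 10. The electron-rich aryl vinyl carbinol may ionize and be captured by methanol or lose water, or palladium may insert into the aryl bromide instead of forming the allyl–boron bond. The fallback sets out from aldehyde 13. Boron-Wittig olefination with CH2(Bpin)2 and lithium 2,2,6,6-tetramethylpiperidide (THF, −78 °C to rt, one extra equivalent of base for the hydroxyl) gives (1R)-1-{2-bromo-3-(methoxymethoxy)-5-methyl-4-[(E)-2-(4,4,5,5-tetramethyl-1,3,2-dioxaborolan-2-yl)ethenyl]phenyl}but-3-en-1-ol F3. Matteson homologation (ICH2Cl, n-BuLi, THF, −78 °C to rt) then inserts the CH2 group with 1,2-migration of the alkenyl group and retention of the (E)-geometry. The fallback rejoins the route at 15.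

Further compounds
F1 | step 14 | (3R,4S)-4-[2-bromo-6-(methoxymethoxy)-4-methylphenyl]-3-{3-bromo-4-[(1R)-1-hydroxy-4-[methoxy(methyl)amino]-4-oxobutyl]-2-(methoxymethoxy)-6-methylphenyl}-4-hydroxy-N-methoxy-N-methylbutanamide | CON(C)C(=O)C[C@H](c1c(C)cc([C@H](O)CCC(=O)N(C)OC)c(Br)c1OCOC)[C@H](O)c1c(Br)cc(C)cc1OCOC
F2 | step 11 | (1R,2S)-1-[2-bromo-6-(methoxymethoxy)-4-methylphenyl]-2-{3-bromo-4-[(1R)-1-hydroxybut-3-en-1-yl]-2-(methoxymethoxy)-6-methylphenyl}but-3-en-1-ol | O[C@@H](c1c(Br)cc(C)cc1OCOC)[C@@H](C=C)c1c(C)cc([C@H](O)CC=C)c(Br)c1OCOC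
F3 | step 10 | (1R)-1-{2-bromo-3-(methoxymethoxy)-5-methyl-4-[(E)-2-(4,4,5,5-tetramethyl-1,3,2-dioxaborolan-2-yl)ethenyl]phenyl}but-3-en-1-ol | C=CC[C@@H](O)c1cc(C)c(/C=C/B2OC(C)(C)C(C)(C)O2)c(OCOC)c1Br
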